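Assumption: ring positions are numbered C1 (ketone), C2 (pentenyl), C3 (ester chain), C4 (OH), C5 (Br), and the target is read as the (4R,5S) trans bromohydrin. In the IUPAC names below this appears as (4S,5R) because the ring is numbered from the chain-bearing carbon. (3-Methyloxetan-3-yl)methanol is taken as a commercial reagent.

## Structural features

The target has one carbocycle, a cyclopent-2-enone, which carries two chains: a (Z)-pent-2-enyl group on C2 and a seven-methylene chain ending in a methyl ester on C3. C4 and C5 are adjacent stereocentres, with the hydroxyl and the bromine trans; the C4 descriptor is S before bromination and R after it, with no change in space, because bromine raises the priority of C5. C5 lies between the ketone and the bromine and can therefore be equilibrated, whereas C4 cannot. The fragile parts are the alpha-bromo-beta-hydroxy ketone, the doubly allylic methylene between the ring alkene and the Z alkene, the Z geometry and the methyl ester. Base would close the trans bromohydrin to an epoxide, cause retro-aldol cleavage or expel the C4 oxygen. The real difficulty is the tetrasubstituted C2=C3 alkene: it bears four different carbon groups, two of them primary alkyl chains so alike that condensation chemistry cannot be relied on to tell them apart. A second difficulty is the absolute configuration at C4, which has no neighbouring stereocentre to lean on before C5 is made. The key step uses the cis relation of C1 and C4 on the C2=C3 alkene, which is the pattern left by anti addition across the alkyne of a propargylic alcohol whose carbinol carbon is C4.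

## Logic of the disconnections

**20 to 17 (through 19 and 18).** The C5–Br bond is cut and the C4 oxygen is given a silyl group. The bromohydrin is the most base-sensitive unit, so it is made last; removing it deletes one stereocentre and leaves a robust hydroxy enone. The forward steps must enolise C5 and not the gamma position or the ester, deliver bromine anti to the C4 substituent, and remove the silyl group without base.

**17 to 15 (through 16).** No skeletal bond is cut; the O–Si bond is removed and the single stereocentre at C4 is traded for the racemate. C4 arises in a ring closure that offers no handle for asymmetric induction, whereas 4-hydroxy enones of this type are good lipase substrates. Everything before 15 can then be made without stereocontrol. The forward step needs an enzyme that acylates the R enantiomer and leaves 16.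

**15 to 14.** The methyl ester is exchanged for a bridged orthoester (a change of functional group, no C–C bond). The carboxyl carbon has to travel through an organomagnesium reagent, and this mask lets the chain be introduced as a nucleophile. The forward step must open the orthoester under acid that the hydroxy enone survives.

**14 to 13.** The C4–C5 ring bond is cut in the aldol sense. The ring disappears; C5 becomes the methyl group of a methyl ketone and C4 an aldehyde, both cis on the C2=C3 alkene. The forward step needs the Z geometry of 13 and a base mild enough to enolise the methyl ketone without deprotonating the doubly activated methylene of the pentenyl group.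

**13 to 12.** Both C=O groups are taken back to carbinols (oxidation level only). A diol is what carbonyl addition of a vinyl metal delivers, and it is stable where 13 is not. The forward step must oxidise both alcohols in one operation so that no hydroxy-carbonyl intermediate can close to a lactol.

**12 to 4, 8 and 9.** Two bonds on the alkene are cut: C3 to the first chain carbon, and C2 to C1. The alkene becomes the alkyne of 4, whose carbinol carbon is C4; the ester chain becomes the nucleophile 8 and C1 with C5 the two-carbon electrophile 9. This is the greatest simplification, and the order of addition decides which chain sits on which alkene carbon. An atom count confirms the fit: 8 carries seven methylenes before the masked carboxyl carbon, and 4 places the Z alkene three bonds from C2. The forward step must add 8 to the alkyne carbon next to the carbinol, place the metal anti to it, hold the vinyl metal geometry until 9 arrives, and leave the skipped enyne alone.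

**4 to 3 and 2, and 2 to 1.** The C(sp)–C(sp3) bond between the alkyne terminus and the allylic carbon is cut, then the C–Br bond. The Z alkene is bought with 1 and never has to be made. The forward coupling must occur at the primary allylic carbon without transposition or Z to E drift.

**8 to 7, 6 and 5.** The C–Mg bond, the orthoester cage and the ester C–O bond are cut in turn, ending at a commercial bromo acid. The forward demand is a carboxyl mask that forms without touching the primary bromide and is inert to magnesium.

## Other disconnections considered

**Alternative 1:** The cut is a carbonylative [2+2+1] disconnection that breaks C3–C4, C1–C2 and C1–C5 at once. The precursor is (Z)-1-(ethenyloxy)non-6-en-3-yne A2, in which the alkyne carbons are C2 and C3, the vinyl carbons are C4 and C5, and a two-carbon ether tether links C3 to the C4 oxygen. Forward, an intramolecular Pauson–Khand reaction under CO with a chiral diphosphine complex of monovalent rhodium would give the bicyclic enone (6aS)-4-[(Z)-pent-2-en-1-yl]-2,3,6,6a-tetrahydro-5H-cyclopenta[b]furan-5-one A1, with C4 set by the catalyst.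
- In its favour: the ring, the enone, the placing of the pentenyl group and the absolute configuration at C4 would come from one catalytic step. On stereochemical economy and on bonds formed per step this is better than the chosen plan, which forms two bonds and no ring in its key step and discards the R half of 15.
- Against it here: the tether leaves only two of the eight chain carbons on C3. The O–CH2 bond of the temporary ring would have to be cleaved selectively beside an allylic C4–O bond, and six carbons with the ester attached by an sp3–sp3 coupling in the presence of the enone. Vinyl ethers are unusual alkene partners for this catalysis, and a metal hydride pathway could move the skipped Z alkene of A2.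
- Comparison: both plans use an oxygen atom to fix regiochemistry (a tether there, an alkoxide chelate here) and both would end with the same bromination, so they are equal on the last steps. Once tether cleavage and chain extension are counted, the alternative is unlikely to be shorter.

**Alternative 2:** The cut runs across C1–C5 and C4–O (a 1,3-dipolar retron), with C2–C3 cut later as an aldol condensation. The halves are (Z)-hept-4-enal oxime A4, carrying C1, C2 and the pentenyl group, and methyl (9S)-9-hydroxyundec-10-enoate A5, carrying C3, C4, C5 and the ester chain. Forward, the nitrile oxide from A4 would add to the vinyl group of the magnesium alkoxide of A5 to give the syn isoxazoline methyl (9S)-9-hydroxy-9-[(5S)-3-[(Z)-hex-3-en-1-yl]-4,5-dihydro-1,2-oxazol-5-yl]nonanoate A3. Oxidation of the free carbinol, reductive N–O cleavage and base-mediated cyclodehydration of the 1,4-diketone would then close C2–C3.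
- In its favour: the route is convergent, and both chains arrive in final form with no orthoester mask (better than the chosen plan). The C4 configuration is relayed from A5, which can be made enantioenriched, so no half of the material is lost (better). The step count to 16 would probably be lower (better).
- Against it here: after the oxidation C4 sits alpha to the C3 ketone and beta to the C1 ketone, so the basic ring closure could epimerise it or expel its oxygen. The closure must also choose between two methylene groups of nearly equal acidity (C2 onto C3 is wanted; the first chain carbon onto C1 gives an isomeric enone). That is exactly the problem the chosen plan settles by construction. The N–O reduction must spare the Z alkene.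
- Comparison: the alternative fixes C4 early and then exposes it, whereas the chosen plan fixes the alkene early and makes C4 late. On structural certainty the chosen plan is stronger; on convergence and step economy the alternative is the better.

**Alternative 3:** The cut is the C2–C3 bond of an isomeric 4-hydroxycyclopentenone, leading back to methyl 8-[5-[(Z)-1-hydroxyhex-3-en-1-yl]furan-2-yl]octanoate A7. The furan carbon bearing the ester chain becomes C3 and the carbinol carbon bearing the pentenyl group becomes C2. Forward, a Piancatelli rearrangement in hot buffered aqueous medium, or with a mild Lewis acid such as Dy(OTf)3, would give racemic trans-4-hydroxy-4-(7-methoxycarbonylheptyl)-5-[(Z)-pent-2-en-1-yl]cyclopent-2-en-1-one A6. The sequence is ionisation, hydration at the substituted furan carbon, ring opening and conrotatory 4π closure. Base or alumina would then have to move the hydroxyl and the alkene to give racemic 15.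
- In its favour: it is the shortest way to the carbocycle and needs no ester mask (better). The two chains are placed on distinct furan positions by separate reactions, so their assignment is as secure as in the chosen plan (equal). The route would join the chosen one at 15 after fewer steps (better).
- Against it here: furylcarbinols with an alkyl group on the far furan carbon are the reluctant substrates for this rearrangement, because the nucleophile must attack a substituted position. Forcing conditions invite loss of water from the carbinol toward the allylic methylene, giving a conjugated furyl diene, and Z to E drift. The transposition would also pass through a dehydrated, dienone-like stage with the skipped diene in place.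
- Comparison: on stereochemistry the two plans are equal, since both deliver racemic 15 for the same resolution. On mildness of the key step (below room temperature, non-acidic) the chosen plan is the safer.

Key step: step 6

## Route

Step 1
Reactants: 1 (Z)-pent-2-en-1-ol
Product: 2 (Z)-1-bromopent-2-ene
Conditions: PBr3 (0.4 equiv), pyridine (cat.), Et2O, −20 to 0 °C
Reagents that add atoms: phosphorus tribromide, BrP(Br)Br
Why: Bromination of a primary allylic alcohol with PBr3 (SN2 on the phosphite ester); at low temperature with a trace of pyridine the Z geometry should be kept and allylic transposition suppressed, and the volatile bromide is used at once.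

Step 2
Reactants: 3 prop-2-yn-1-ol; 2 (Z)-1-bromopent-2-ene
Product: 4 (Z)-oct-5-en-2-yn-1-ol
Conditions: CuI (10 mol%), K2CO3 (1.5 equiv), Bu4NCl (10 mol%), DMF, rt
Reagents that add atoms: none
Why: Copper-catalysed C(sp)–C(sp3) coupling of a terminal alkyne with an allylic halide: the copper acetylide formed with carbonate attacks the primary carbon of 2 (SN2, not SN2'), the free hydroxyl needs no protection, and no allyl cation or π-allyl metal species arises that could scramble the Z alkene.

Step 3
Reactants: 5 8-bromooctanoic acid
Product: 6 (3-methyloxetan-3-yl)methyl 8-bromooctanoate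
Conditions: (3-methyloxetan-3-yl)methanol (1.1 equiv), DCC, DMAP (cat.), CH2Cl2, 0 °C to rt
Reagents that add atoms: (3-methyloxetan-3-yl)methanol, CC1(CO)COC1
Why: Steglich esterification; the neutral carbodiimide conditions leave the primary bromide and the strained oxetane untouched.

Step 4
Reactants: 6 (3-methyloxetan-3-yl)methyl 8-bromooctanoate
Product: 7 1-(7-bromoheptyl)-4-methyl-2,6,7-trioxabicyclo[2.2.2]octane
Conditions: BF3·OEt2 (0.25 equiv), CH2Cl2, −15 °C to rt; Et3N quench
Reagents that add atoms: none
Why: Lewis-acid rearrangement of an oxetanyl ester to a bridged orthoester: BF3 opens the oxetane with participation of the ester carbonyl oxygen and the resulting dioxanylium ion is closed by the freed alkoxide; the orthoester removes the acidity and electrophilicity of the carboxyl group and is purified on base-washed silica.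

Step 5
Reactants: 7 1-(7-bromoheptyl)-4-methyl-2,6,7-trioxabicyclo[2.2.2]octane
Product: 8 7-(4-methyl-2,6,7-trioxabicyclo[2.2.2]octan-1-yl)heptylmagnesium bromide
Conditions: Mg turnings (activated by a crystal of I2), THF, 35 °C; titrated, used as solution
Reagents that add atoms: magnesium, [Mg]
Why: Grignard formation by insertion of magnesium into the primary C–Br bond; the bridged orthoester has no carbonyl group and is inert to the organomagnesium.

Step 6
Reactants: 4 (Z)-oct-5-en-2-yn-1-ol; 8 7-(4-methyl-2,6,7-trioxabicyclo[2.2.2]octan-1-yl)heptylmagnesium bromide; 9 acetaldehyde
Product: 12 (2Z,5Z)-3-(1-hydroxyethyl)-2-[7-(4-methyl-2,6,7-trioxabicyclo[2.2.2]octan-1-yl)heptyl]octa-2,5-dien-1-ol (racemic at the secondary carbinol), via chloromagnesium alkoxide of the enynol 10 (not isolated), via chelated vinylmagnesium oxamagnesacycle 11 (not isolated)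
Conditions: MeMgCl (1.0 equiv), THF, −20 °C; 8 (1.6 equiv), CuI (15 mol%), THF/Et2O, −20 to 10 °C; then 9 (4 equiv), −40 to 0 °C; aq. NH4Cl/NH3 (pH 8)
Reagents that add atoms: none
Why: MeMgCl first turns 4 into alkoxide 10 so that none of 8 is spent as a base; an organocopper species formed from 8 and CuI then adds across the alkyne of 10, the alkyl group going to the carbon next to the carbinol carbon and the metal to the distal carbon, anti, because only this arrangement lets the alkoxide oxygen hold the new vinyl–metal bond in the five-membered oxamagnesacycle 11. Transmetallation to magnesium returns the copper, and 11 adds as a vinyl Grignard reagent to the carbonyl group of 9, forming the C2–C1 bond with retention of alkene geometry. The closest known reaction type is the copper-catalysed, hydroxyl-directed anti carbomagnesiation of 2-alkyn-1-ols with primary alkyl Grignard reagents, followed by electrophilic trapping of the chelated vinylmagnesium. No ring of the target is closed; the only ring formed is the transient chelate 11. The one new stereocentre, the secondary carbinol, is formed without control as a racemate and is erased in step 7, while the alkene geometry (C1 and C4 cis) is dictated by the chelate. The step needs regiocontrol (chain on C3, acetaldehyde carbon on C2), anti addition and survival of the skipped enyne; the alkoxide chelate secures the first two, and copper catalysis below room temperature should leave the doubly activated methylene and the Z alkene alone.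

Step 7
Reactants: 12 (2Z,5Z)-3-(1-hydroxyethyl)-2-[7-(4-methyl-2,6,7-trioxabicyclo[2.2.2]octan-1-yl)heptyl]octa-2,5-dien-1-ol
Product: 13 (2Z,5Z)-3-acetyl-2-[7-(4-methyl-2,6,7-trioxabicyclo[2.2.2]octan-1-yl)heptyl]octa-2,5-dienal
Conditions: (COCl)2 (3 equiv), DMSO (6 equiv), CH2Cl2, −78 °C; Et3N (10 equiv), −78 to −20 °C; crude used at once
Reagents that add atoms: none
Why: Swern oxidation: both carbinols are converted into alkoxysulfonium ions at −78 °C before any base is present, so no hydroxy-carbonyl intermediate exists that could lactolise and aromatise to a furan; the alkene is not touched, so the Z geometry of 12 is carried into 13, and excess DMSO buffers the HCl that could open the orthoester.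

Step 8
Reactants: 13 (2Z,5Z)-3-acetyl-2-[7-(4-methyl-2,6,7-trioxabicyclo[2.2.2]octan-1-yl)heptyl]octa-2,5-dienal
Product: 14 rac-4-hydroxy-3-[7-(4-methyl-2,6,7-trioxabicyclo[2.2.2]octan-1-yl)heptyl]-2-[(Z)-pent-2-en-1-yl]cyclopent-2-en-1-one
Conditions: NaHCO3/Na2CO3 buffer (pH 9, 0.2 equiv base), THF/H2O, 0 °C to rt
Reagents that add atoms: none
Why: Intramolecular aldol addition: the methyl ketone enolate (C5) adds to the aldehyde (C4) held cis across the alkene, a 5-(enolendo)-exo-trig closure of the kind by which cis-enediones give 4-hydroxycyclopentenones; dehydration should not follow because it would give a cyclopentadienone, and C4 is formed as a racemate.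

Step 9
Reactants: 14 rac-4-hydroxy-3-[7-(4-methyl-2,6,7-trioxabicyclo[2.2.2]octan-1-yl)heptyl]-2-[(Z)-pent-2-en-1-yl]cyclopent-2-en-1-one
Product: 15 rac-methyl 8-[5-hydroxy-3-oxo-2-[(Z)-pent-2-en-1-yl]cyclopent-1-en-1-yl]octanoate
Conditions: TsOH·H2O (0.2 equiv), MeOH, H2O (2 equiv), rt to 40 °C
Reagents that add atoms: methanol, CO; water, O
Why: Acid-catalysed orthoester hydrolysis to the triol monoester followed by Fischer-type transesterification in methanol; the 4-hydroxy enone should tolerate mild acid because ionisation at C4 would place positive charge on C2, next to the carbonyl group.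

Step 10
Reactants: 15 rac-methyl 8-[5-hydroxy-3-oxo-2-[(Z)-pent-2-en-1-yl]cyclopent-1-en-1-yl]octanoate
Product: 16 methyl 8-[(5S)-5-hydroxy-3-oxo-2-[(Z)-pent-2-en-1-yl]cyclopent-1-en-1-yl]octanoate
Conditions: Amano lipase PS (Burkholderia cepacia), vinyl acetate (3 equiv), MTBE, 30 °C, stopped just past half conversion; chromatography
Reagents that add atoms: none
Why: Lipase-catalysed kinetic resolution by irreversible transesterification with an enol ester: by the empirical size model for lipases (large group C3 with its chain, medium group C5H2) the R enantiomer should be acetylated and the S alcohol 16 left, as is usual for 4-hydroxycyclopent-2-enones.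

Step 11
Reactants: 16 methyl 8-[(5S)-5-hydroxy-3-oxo-2-[(Z)-pent-2-en-1-yl]cyclopent-1-en-1-yl]octanoate
Product: 17 methyl 8-[(5S)-3-oxo-2-[(Z)-pent-2-en-1-yl]-5-(triethylsilyloxy)cyclopent-1-en-1-yl]octanoate
Conditions: Et3SiCl (1.2 equiv), imidazole (2 equiv), CH2Cl2, 0 °C
Reagents that add atoms: chlorotriethylsilane, CC[Si](Cl)(CC)CC
Why: Silyl ether formation (chlorosilane, imidazole); the triethylsilyl group masks the hydroxyl for the enolate step, screens one face of C5 and can later be removed under mildly acidic fluoride conditions.

Step 12
Reactants: 17 methyl 8-[(5S)-3-oxo-2-[(Z)-pent-2-en-1-yl]-5-(triethylsilyloxy)cyclopent-1-en-1-yl]octanoate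
Product: 19 methyl 8-[(4S,5R)-4-bromo-3-oxo-2-[(Z)-pent-2-en-1-yl]-5-(triethylsilyloxy)cyclopent-1-en-1-yl]octanoate, via trimethylsilyl dienol ether 18 (not isolated)
Conditions: Me3SiCl (1.3 equiv), LiN(SiMe3)2 (1.1 equiv), THF, −78 °C; then NBS (1.05 equiv), −78 to −30 °C
Reagents that add atoms: N-bromosuccinimide, O=C1CCC(=O)N1Br
Why: Kinetic alpha'-deprotonation of the enone at C5 by the lithium amide with in situ O-silylation gives 18, and electrophilic bromination of this silyl enol ether by NBS should occur at C5 on the face anti to the C4 silyloxy group, which places bromine trans to oxygen; a cis epimer would equilibrate to the trans one through the enol. The ketone alpha' protons are far more acidic than those of the ester, and the electron-rich enol ether should outpace the isolated Z alkene toward NBS.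

Step 13
Reactants: 19 methyl 8-[(4S,5R)-4-bromo-3-oxo-2-[(Z)-pent-2-en-1-yl]-5-(triethylsilyloxy)cyclopent-1-en-1-yl]octanoate
Product: 20 methyl 8-[(4S,5R)-4-bromo-5-hydroxy-3-oxo-2-[(Z)-pent-2-en-1-yl]cyclopent-1-en-1-yl]octanoate
Conditions: HF·pyridine, THF, 0 °C
Reagents that add atoms: none
Why: Fluoride-mediated desilylation under buffered acidic conditions; base is avoided because the trans bromohydrin would close to an epoxide or undergo retro-aldol cleavage, and neither stereocentre is touched.

## Compound list

1 | (Z)-pent-2-en-1-ol | CC/C=C\CO | starting material
2 | (Z)-1-bromopent-2-ene | CC/C=C\CBr | intermediate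
3 | prop-2-yn-1-ol | C#CCO | starting material
4 | (Z)-oct-5-en-2-yn-1-ol | CC/C=C\CC#CCO | intermediate
5 | 8-bromooctanoic acid | OC(=O)CCCCCCCBr | starting material
6 | (3-methyloxetan-3-yl)methyl 8-bromooctanoate | CC1(COC(=O)CCCCCCCBr)COC1 | intermediate
7 | 1-(7-bromoheptyl)-4-methyl-2,6,7-trioxabicyclo[2.2.2]octane | CC12COC(CCCCCCCBr)(OC1)OC2 | intermediate
8 | 7-(4-methyl-2,6,7-trioxabicyclo[2.2.2]octan-1-yl)heptylmagnesium bromide | CC12COC(CCCCCCC[Mg]Br)(OC1)OC2 | intermediate
9 | acetaldehyde | CC=O | starting material
10 | chloromagnesium (Z)-oct-5-en-2-yn-1-olate | CC/C=C\CC#CCO[Mg]Cl | intermediate (not isolated)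
11 | 4-[7-(4-methyl-2,6,7-trioxabicyclo[2.2.2]octan-1-yl)heptyl]-3-[(Z)-pent-2-en-1-yl]-2,5-dihydro-1,2-oxamagnesole | CC/C=C\CC1=C(CCCCCCCC23OCC(C)(CO2)CO3)CO[Mg]1 | intermediate (not isolated)
12 | (2Z,5Z)-3-(1-hydroxyethyl)-2-[7-(4-methyl-2,6,7-trioxabicyclo[2.2.2]octan-1-yl)heptyl]octa-2,5-dien-1-ol, racemic at the secondary carbinol | OC/C(CCCCCCCC12OCC(C)(CO1)CO2)=C(\C(C)O)C/C=C\CC | intermediate
13 | (2Z,5Z)-3-acetyl-2-[7-(4-methyl-2,6,7-trioxabicyclo[2.2.2]octan-1-yl)heptyl]octa-2,5-dienal | O=C/C(CCCCCCCC12OCC(C)(CO1)CO2)=C(\C(C)=O)C/C=C\CC | intermediate
14 | rac-4-hydroxy-3-[7-(4-methyl-2,6,7-trioxabicyclo[2.2.2]octan-1-yl)heptyl]-2-[(Z)-pent-2-en-1-yl]cyclopent-2-en-1-one | CC/C=C\CC1=C(CCCCCCCC23OCC(C)(CO2)CO3)C(O)CC1=O | intermediate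
15 | rac-methyl 8-[5-hydroxy-3-oxo-2-[(Z)-pent-2-en-1-yl]cyclopent-1-en-1-yl]octanoate | CC/C=C\CC1=C(CCCCCCCC(=O)OC)C(O)CC1=O | intermediate
16 | methyl 8-[(5S)-5-hydroxy-3-oxo-2-[(Z)-pent-2-en-1-yl]cyclopent-1-en-1-yl]octanoate | CC/C=C\CC1=C(CCCCCCCC(=O)OC)[C@@H](O)CC1=O | intermediate
17 | methyl 8-[(5S)-3-oxo-2-[(Z)-pent-2-en-1-yl]-5-(triethylsilyloxy)cyclopent-1-en-1-yl]octanoate | CC/C=C\CC1=C(CCCCCCCC(=O)OC)[C@@H](O[Si](CC)(CC)CC)CC1=O | intermediate
18 | methyl 8-[(5S)-2-[(Z)-pent-2-en-1-yl]-5-(triethylsilyloxy)-3-(trimethylsilyloxy)cyclopenta-1,3-dien-1-yl]octanoate | CC/C=C\CC1=C(CCCCCCCC(=O)OC)[C@@H](O[Si](CC)(CC)CC)C=C1O[Si](C)(C)C | intermediate (not isolated)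
19 | methyl 8-[(4S,5R)-4-bromo-3-oxo-2-[(Z)-pent-2-en-1-yl]-5-(triethylsilyloxy)cyclopent-1-en-1-yl]octanoate | CC/C=C\CC1=C(CCCCCCCC(=O)OC)[C@@H](O[Si](CC)(CC)CC)[C@H](Br)C1=O | intermediate
20 | methyl 8-[(4S,5R)-4-bromo-5-hydroxy-3-oxo-2-[(Z)-pent-2-en-1-yl]cyclopent-1-en-1-yl]octanoate | CC/C=C\CC1=C(CCCCCCCC(=O)OC)[C@@H](O)[C@H](Br)C1=O | target

## Step count and least certain steps

Total: 13 steps. Longest linear sequence: 11 steps (steps 3 to 13, from 5 to 20).

**Step 6 (key step).** The most likely failures are incomplete carbometallation of the internal alkyne, because alkyl transfer from copper to a hindered alkynol alkoxide is slow, and proton transfer from enolisable 9 to the hindered vinylmagnesium in place of carbonyl addition. Long reaction times also risk base-induced migration of the skipped enyne. The fallback sets out from 4 (with 8) and comes back at 12. The carbomagnesiation is run as before, but 11 is quenched with I2, which cannot be enolised, to give the vinyl iodide (2Z,5Z)-3-iodo-2-[7-(4-methyl-2,6,7-trioxabicyclo[2.2.2]octan-1-yl)heptyl]octa-2,5-dien-1-ol F1. This iodide is then joined to 9 in a separate Nozaki–Hiyama–Kishi coupling (CrCl2, NiCl2 cat., DMF), which tolerates the free hydroxyl and the orthoester and should give 12 with the alkene geometry retained.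

**Step 7.** The risks are opening of the orthoester by HCl released while the alkoxysulfonium ions form, incomplete oxidation of one carbinol followed by lactolisation and aromatisation, and Z to E isomerisation of the enedione by reversible conjugate addition. The fallback sets out from 12 and comes back at 13. It makes the aromatisation the intended path: one oxidation with pyridinium chlorochromate, [C5H5NH][CrO3Cl], in CH2Cl2 is followed by spontaneous cyclodehydration to the furan 1-[7-[5-methyl-4-[(Z)-pent-2-en-1-yl]furan-3-yl]heptyl]-4-methyl-2,6,7-trioxabicyclo[2.2.2]octane F2. Oxidative ring opening of the furan with NBS and NaHCO3 in aqueous acetone at −15 °C should then give the Z keto-enal 13, since the furan is far more electron-rich than the side-chain alkene.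

**Step 8.** The risks are deprotonation at the doubly activated methylene of the pentenyl group (gamma to the aldehyde and allylic), which would move double bonds into conjugation, isomerisation to the E enedione that cannot close, and a slow closure because the enolate must twist out of conjugation. The fallback sets out from 13 and comes back at 14. It replaces the reversible base-mediated enolate by a preformed enol silane: soft enolisation of the methyl ketone (Me3SiOTf, Et3N, CH2Cl2, −78 °C) gives (2Z,5Z)-2-[7-(4-methyl-2,6,7-trioxabicyclo[2.2.2]octan-1-yl)heptyl]-3-[1-(trimethylsilyloxy)ethenyl]octa-2,5-dienal F3. An intramolecular Mukaiyama aldol addition (BF3·OEt2, CH2Cl2, −78 °C, NaHCO3 quench) then closes C4–C5 without any free base.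

**Step 10.** The risks are slow acylation or poor discrimination between the enantiomers because the chain on C3 crowds the carbinol, and stray acyl transfer involving the methyl ester. The fallback sets out from 15 and comes back at 16. It gives up kinetic resolution for preparative chromatography of the racemate on a chiral stationary phase; no new compound is made (F0).

**Step 12.** The risks are loss of the silyloxy group from the C5 enolate (E1cB, leading toward a cyclopentadienone), competing deprotonation of the ester, attack of the bromine source on the Z alkene or the doubly allylic position, and incomplete facial selectivity; the last is correctable by equilibration. The fallback sets out from 16 and comes back at 20, bypassing 17 and 19. The free alcohol is deprotonated twice with LiN(SiMe3)2 (2.2 equiv), so that the group beta to the enolate is an alkoxide, a poor leaving group. Both oxygens are then silylated with Me3SiCl to give methyl 8-[(5S)-2-[(Z)-pent-2-en-1-yl]-3,5-bis(trimethylsilyloxy)cyclopenta-1,3-dien-1-yl]octanoate F4. NBS converts this into methyl 8-[(4S,5R)-4-bromo-3-oxo-2-[(Z)-pent-2-en-1-yl]-5-(trimethylsilyloxy)cyclopent-1-en-1-yl]octanoate F5, and dilute aqueous acid on work-up removes the labile silyl ether to give 20.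

## Further compounds

F1 | step 6 | (2Z,5Z)-3-iodo-2-[7-(4-methyl-2,6,7-trioxabicyclo[2.2.2]octan-1-yl)heptyl]octa-2,5-dien-1-ol | OC/C(CCCCCCCC12OCC(C)(CO1)CO2)=C(\I)C/C=C\CC
F2 | step 7 | 1-[7-[5-methyl-4-[(Z)-pent-2-en-1-yl]furan-3-yl]heptyl]-4-methyl-2,6,7-trioxabicyclo[2.2.2]octane | Cc1occ(CCCCCCCC23OCC(C)(CO2)CO3)c1C/C=C\CC
F3 | step 8 | (2Z,5Z)-2-[7-(4-methyl-2,6,7-trioxabicyclo[2.2.2]octan-1-yl)heptyl]-3-[1-(trimethylsilyloxy)ethenyl]octa-2,5-dienal | O=C/C(CCCCCCCC12OCC(C)(CO1)CO2)=C(\C(=C)O[Si](C)(C)C)C/C=C\CC
F0 | step 10 | none | none
F4 | step 12 | methyl 8-[(5S)-2-[(Z)-pent-2-en-1-yl]-3,5-bis(trimethylsilyloxy)cyclopenta-1,3-dien-1-yl]octanoate | CC/C=C\CC1=C(CCCCCCCC(=O)OC)[C@@H](O[Si](C)(C)C)C=C1O[Si](C)(C)C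
F5 | step 12 | methyl 8-[(4S,5R)-4-bromo-3-oxo-2-[(Z)-pent-2-en-1-yl]-5-(trimethylsilyloxy)cyclopent-1-en-1-yl]octanoate | CC/C=C\CC1=C(CCCCCCCC(=O)OC)[C@@H](O[Si](C)(C)C)[C@H](Br)C1=O
A1 | alternative 1 | (6aS)-4-[(Z)-pent-2-en-1-yl]-2,3,6,6a-tetrahydro-5H-cyclopenta[b]furan-5-one | CC/C=C\CC1=C2CCO[C@H]2CC1=O
A2 | alternative 1 | (Z)-1-(ethenyloxy)non-6-en-3-yne | C=COCCC#CC/C=C\CC
A3 | alternative 2 | methyl (9S)-9-hydroxy-9-[(5S)-3-[(Z)-hex-3-en-1-yl]-4,5-dihydro-1,2-oxazol-5-yl]nonanoate | CC/C=C\CCC1=NO[C@@H](C1)[C@@H](O)CCCCCCCC(=O)OC
A4 | alternative 2 | (Z)-hept-4-enal oxime | CC/C=C\CCC=NO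
A5 | alternative 2 | methyl (9S)-9-hydroxyundec-10-enoate | C=C[C@@H](O)CCCCCCCC(=O)OC
A6 | alternative 3 | rac-trans-4-hydroxy-4-(7-methoxycarbonylheptyl)-5-[(Z)-pent-2-en-1-yl]cyclopent-2-en-1-one (one enantiomer drawn) | O=C1C=C[C@@](O)(CCCCCCCC(=O)OC)[C@H]1C/C=C\CC
A7 | alternative 3 | methyl 8-[5-[(Z)-1-hydroxyhex-3-en-1-yl]furan-2-yl]octanoate | CC/C=C\CC(O)c1ccc(CCCCCCCC(=O)OC)o1
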